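The runs were generated by integration from invented constants; the scatter is artificial.

Substrate, target and side product together hold the charge at every moment, and the last midnight reading sums to 99.0 %.

all flasks: substrate 30 mM; added ligand 0.18 mM

| run | free catalyst | remark | time |
|---|---|---|---|
| midnight | 0.24 mM | run made earlier |  |
| noon | 0.54 mM | run made earlier |  |
| dusk | 0.79 mM | run made earlier |  |
| beta | 0.28 mM |  | 2.5 d |
| delta | 1.1 mM |  | 2.5 d |
| theta | 0.56 mM |  | 2.5 d |

| run | time / h | substrate / % | side product / % | target / % |
|---|---|---|---|---|
| midnight | 6.00 | 94.2 | 3.3 | 3.1 |
| midnight | 12.0 | 88.2 | 6.7 | 6.5 |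
| midnight | 20.0 | 80.8 | 10.1 | 9.1 |
| midnight | 25.0 | 77.5 | 12.1 | 10.9 |
| midnight | 30.0 | 72.9 | 14.4 | 11.7 |
| noon | 2.50 | 94.8 | 1.4 | 3.2 |
| noon | 8.00 | 86.9 | 3.9 | 9.4 |
| noon | 15.0 | 79.1 | 7.7 | 13.8 |
| noon | 20.0 | 74.1 | 9.8 | 16.8 |
| noon | 30.0 | 66.8 | 13.5 | 20.4 |
| dusk | 6.00 | 86.3 | 2.7 | 10.7 |
| dusk | 12.0 | 79.0 | 5.8 | 16.1 |
| dusk | 20.0 | 70.5 | 8.3 | 21.2 |
| dusk | 25.0 | 65.7 | 10.9 | 22.7 |
| dusk | 30.0 | 61.7 | 12.8 | 24.5 |

(each reading ± 0.5 percentage points)

- which of these there is most of at the end, counted by the substrate in it, beta (side product / substrate / target)
- which of these there is most of at the end, counted by the substrate in it, delta (side product / substrate / target)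
- which of these there is most of at the end, counted by the substrate in it, theta (side product / substrate / target)
- amount of the one of these that there is most of at the end, in percent of the substrate charged, beta
- amount of the one of these that there is most of at the end, in percent of the substrate charged, delta
- amount of the one of these that there is most of at the end, in percent of the substrate charged, theta

- steps thought possible: 2 free catalyst -> spent catalyst; substrate -> side product; substrate + free catalyst -> free catalyst + target; free catalyst + added ligand <-> idle complex

Pooling the last readings of the three runs, I read the side step as first order in substrate, with side product growing at 0.00541 h⁻¹. With that step acting by itself, substrate at 2.5 d stands at 72.3 %, my bound from above. What the catalyst adds I call the dose: the natural log of charge over substrate left, minus that constant times the time, a pseudo-first-order exposure whose constant falls.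

Theta's charge of free catalyst is 1.04 times noon's, so I treat theta as noon continued. Noon's dose reads 0.153 at 15.0 h and 0.241 at 30.0 h. If free catalyst goes by pairs into spent catalyst, as one of the steps thought possible has it, the dose gained per hour falls, and a second stretch equal to the first then gives my bound from below for theta, 44.6 %.

Noon's second stretch of 15.0 h gave less dose than its first. If each later stretch repeated that gain, the dose at the end is 0.417 and substrate 47.6 %. If each shrank by the same factor, as under a first-order loss, the dose is 0.320 and substrate 52.5 %; I take this as the low end of the dose for theta, since a loss by pairs slows as it thins. Subtracting substrate and the least side product from the charge leaves theta's target at most 36.9 %, and the upper bound leaves its side product at most 27.7 %, both less than its substrate.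

The forecast names substrate, substrate and substrate for beta, delta and theta, with 55.5 %, 43.5 % and 49 %, on the ground that “the catalyst dies by second-order decay”. Its theta value lies inside my tightened bracket.

The flasks give substrate at 56.3 % in beta, substrate at 45.1 % in delta and substrate at 50.4 % in theta, and theta also lies inside the bracket.

    2 free catalyst → spent catalyst (k = 130 M⁻¹ h⁻¹)
    substrate → side product (k = 0.00550 h⁻¹)
    substrate + free catalyst → free catalyst + target (k = 40.0 M⁻¹ h⁻¹)
    free catalyst + added ligand ⇌ idle complex, settled at all times (K = 4500 M⁻¹)

Theta's end gives a dose of 0.360, which is 1.49 times noon's at its last reading. Delta's end gives 0.471. The neighbouring flask is delta read at 40 h. Taking the dose gained per hour as falling, as in noon's readings, I place its dose below delta's end value and above 0.667 of it. That puts substrate between 50.3 % and 58.8 %. The neighbouring flask holds 54.1 % substrate.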